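**Retrosynthetic overview**

- Feature: in unit 1 (5,7-dihydroxy half) the O1–C2 bond of ring C lies β to the C4 ketone and C3 is an enolisable CH carrying the C3–C3'' link, so 2,3-trans is the resting arrangement. In unit 2 (7-methoxy half) C2''/C3'' are cis, which is what syn addition of H2 to a flat flavone C2''=C3'' bond gives.
- Disconnections, backwards: benzyl ether cleavage; syn hydrogenation of the unit 2 flavone; O1–C2 oxa-Michael closure of an α-(flavon-3-yl)-2'-hydroxychalcone; Knoevenagel formation of Cα=Cβ with 4-methoxybenzaldehyde; Pd-catalysed α-arylation joining the unit 1 acetyl carbon to C3'' of a 3-iodoflavone.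
- Ring order: ring C of unit 2 first, as a 4H-chromen-4-one (step 1); ring C of unit 1 second (step 9); ring C of unit 2 is saturated last (step 10). All benzene rings come from the starting materials.

Key step: step 9

Assumption: the (R,R) form of SINpEt·HBF4 (1,3-bis[(R)-1-(naphthalen-1-yl)ethyl]-4,5-dihydroimidazolium tetrafluoroborate) is taken to give 2''S,3''S. If a first run shows the opposite sense, the (S,S) salt is used, with no other change. Of the quinidine- and quinine-derived thioureas, the one that gives 2S, as shown by a first run, is used in step 9.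

**Step 1**
Reactants: 1 1-(2,6-dihydroxy-4-methoxyphenyl)ethanone; 2 4-methoxybenzoyl chloride
Product: 4 5-hydroxy-7-methoxy-2-(4-methoxyphenyl)-4H-chromen-4-one, via β-diketone 3 (not isolated)
Conditions: LiN(SiMe3)2 (4.2 equiv), THF, −78 °C to rt; aq HCl work-up; then AcOH, H2SO4 (cat.), 95 °C
Reagents that add atoms: none
Why: C-acylation of the lithium polyanion of 1 by 2 (a one-flask Baker–Venkataraman-type Claisen condensation) gives β-diketone 3, and acid-catalysed cyclodehydration closes the pyranone ring; the two hydroxyls of 1 are equivalent, so only one flavone can form and the second hydroxyl ends as the chelated 5-OH.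

**Step 2**
Reactants: 4 5-hydroxy-7-methoxy-2-(4-methoxyphenyl)-4H-chromen-4-one
Product: 5 5-(benzyloxy)-7-methoxy-2-(4-methoxyphenyl)-4H-chromen-4-one
Conditions: BnBr (1.5 equiv), K2CO3, DMF, 70 °C
Reagents that add atoms: benzyl bromide, BrCc1ccccc1
Why: Williamson etherification; the 5-OH is hydrogen-bonded to C4=O and therefore needs warm DMF, and no other acidic site is present.

**Step 3**
Reactants: 5 5-(benzyloxy)-7-methoxy-2-(4-methoxyphenyl)-4H-chromen-4-one
Product: 7 5-(benzyloxy)-3-iodo-7-methoxy-2-(4-methoxyphenyl)-4H-chromen-4-one, via 3-lithioflavone 6 (not isolated)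
Conditions: LiN(iPr)2 (1.3 equiv), THF, −78 °C; then I2, −78 °C to 0 °C
Reagents that add atoms: iodine, II
Why: Directed lithiation removes C3–H, the vinylic proton next to the lithium-binding carbonyl, and iodine quenches the vinyllithium at C3 while the cold keeps it from opening the ring.

**Step 4**
Reactants: 8 1-(2,4,6-trihydroxyphenyl)ethanone
Product: 9 1-[2,4-bis(benzyloxy)-6-hydroxyphenyl]ethanone
Conditions: BnBr (2.05 equiv), K2CO3, DMF, 0 °C to rt
Reagents that add atoms: benzyl bromide, BrCc1ccccc1
Why: Williamson etherification under substrate control: the 4-OH and one ortho OH alkylate, while the last ortho hydroxyl is locked in a hydrogen bond to the acetyl group and reacts far more slowly with a weak base at room temperature.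

**Step 5**
Reactants: 9 1-[2,4-bis(benzyloxy)-6-hydroxyphenyl]ethanone
Product: 10 1-[2,4-bis(benzyloxy)-6-(methoxymethoxy)phenyl]ethanone
Conditions: MOMCl, Cs2CO3, DMF, rt
Reagents that add atoms: chloromethyl methyl ether, COCCl
Why: Williamson-type O-alkylation of the chelated phenol with the stronger carbonate; the MOM ether keeps this oxygen from adding to the enone made in step 7, withstands the bases of steps 6 and 7 and, unlike an allyl ether, is inert to zerovalent palladium.

**Step 6**
Reactants: 10 1-[2,4-bis(benzyloxy)-6-(methoxymethoxy)phenyl]ethanone; 7 5-(benzyloxy)-3-iodo-7-methoxy-2-(4-methoxyphenyl)-4H-chromen-4-one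
Product: 11 1-[2,4-bis(benzyloxy)-6-(methoxymethoxy)phenyl]-2-[5-(benzyloxy)-7-methoxy-2-(4-methoxyphenyl)-4-oxo-4H-chromen-3-yl]ethanone
Conditions: Pd2(dba)3 (2.5 mol %), Xantphos (6 mol %), K3PO4 (2.5 equiv), toluene, 90 °C
Reagents that add atoms: none
Why: Palladium-catalysed α-arylation of a methyl ketone: oxidative addition of the C3–I bond to zerovalent palladium, exchange of iodide for the enolate of 10 and C–C reductive elimination join the acetyl carbon to C3 of the flavone; phosphate is too weak to open the pyranone and the hindered product resists a second arylation.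

**Step 7**
Reactants: 11 MOM-protected aryl (flavon-3-yl)methyl ketone; 12 4-methoxybenzaldehyde
Product: 13 (E)-1-[2,4-bis(benzyloxy)-6-(methoxymethoxy)phenyl]-2-[5-(benzyloxy)-7-methoxy-2-(4-methoxyphenyl)-4-oxo-4H-chromen-3-yl]-3-(4-methoxyphenyl)prop-2-en-1-one
Conditions: piperidine (0.3 equiv), AcOH (0.3 equiv), toluene, reflux, Dean–Stark
Reagents that add atoms: none
Why: Knoevenagel condensation: the methylene of 11, acidified by the ketone and the flavonyl group, adds to the iminium ion of 12 and water is removed azeotropically, which should give the more stable E alkene with the anisyl group trans to the aroyl group; the MOM ether prevents the racemic ring closure that a free 2'-OH would undergo under these conditions.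

**Step 8**
Reactants: 13 MOM-protected α-(flavon-3-yl)chalcone
Product: 14 (E)-1-[2,4-bis(benzyloxy)-6-hydroxyphenyl]-2-[5-(benzyloxy)-7-methoxy-2-(4-methoxyphenyl)-4-oxo-4H-chromen-3-yl]-3-(4-methoxyphenyl)prop-2-en-1-one
Conditions: HCl (1 M in MeOH), THF, 0 °C to rt; pH 7 buffer work-up
Reagents that add atoms: none
Why: Acid-catalysed acetal exchange with methanol removes the MOM group as dimethoxymethane; benzyl ethers and both enones are inert to dilute acid at room temperature, and without base the freed phenol should stay hydrogen-bonded to the ketone and not cyclise.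

**Step 9**
Reactants: 14 2'-hydroxy-α-(flavon-3-yl)chalcone
Product: 15 (2S,3R)-5,7-bis(benzyloxy)-3-[5-(benzyloxy)-7-methoxy-2-(4-methoxyphenyl)-4-oxo-4H-chromen-3-yl]-2-(4-methoxyphenyl)chroman-4-one
Conditions: N-[3,5-bis(trifluoromethyl)phenyl]thiourea of 9-amino-9-deoxy-epi-quinidine or 9-amino-9-deoxy-epi-quinine (10 mol %, pseudo-enantiomer chosen for the 2S configuration of 15), toluene, −25 °C; then filtration through SiO2
Reagents that add atoms: none
Why: The quinuclidine nitrogen of the catalyst takes up the 2'-OH proton while the thiourea N–H pair binds the chalcone carbonyl (the flavone C4'' carbonyl can act as a second acceptor, in the place of the ester of an alkylidene β-keto ester), and the phenoxide oxygen adds to Cβ to form O1–C2. The closest known reaction is the cinchona-thiourea-catalysed intramolecular oxa-Michael cyclisation of α-substituted 2'-hydroxychalcones to flavanones, applied here to an α-heteroaryl member. Ring C of unit 1 closes in the 6-endo-trig mode. C2 is set by the catalyst, which exposes one face of the E alkene to the tethered oxygen, and C3 is set on protonation of the enol and then by equilibration through that enol to the trans-diequatorial 2S,3R isomer. The step needs enantioface selectivity at Cβ and chemoselectivity for the chalcone over the flavone: the single E geometry from step 7 and the 6'-benzyloxy group, which leaves only one hydroxyl able to close, serve the first, and the flavone C2'' is a fully substituted vinylogous-ester carbon that the phenol could reach only through a seven-membered ring. Erosion of C2 by retro-Michael opening through the acidic C3–H is held back by the low temperature, the absence of added base and removal of the catalyst on silica at full conversion.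

**Step 10**
Reactants: 15 (2S,3R)-flavanone bearing the flavon-3-yl group
Product: 16 (2S,3R)-5,7-bis(benzyloxy)-3-[(2S,3S)-5-(benzyloxy)-7-methoxy-2-(4-methoxyphenyl)-4-oxochroman-3-yl]-2-(4-methoxyphenyl)chroman-4-one
Conditions: Ru(cod)(2-methylallyl)2 (5 mol %), (R,R)-SINpEt·HBF4 (10 mol %), KOtBu (9 mol %), hexane, 70 °C, preformed; then 15, toluene, H2 (100 bar), 25 °C, stopped at consumption of 15
Reagents that add atoms: none
Why: Proposed new method: the chiral Ru–carbene complex is expected to bind one face of the flavone enone, chosen by the naphthylethyl groups of the carbene, and to pass both hydrogens from the metal to C2'' and C3'' on that face (syn addition), so the two new centres arise together as 2''S,3''S-cis without an enolate or free alkoxide that could epimerise C3 or C3'', and the two ketones, each flanked by an ortho benzyloxy group and a branched α-carbon, should be reduced more slowly than the enone; the closest known reaction is the Ru–NHC-catalysed asymmetric hydrogenation of the C2=C3 bond of 2-aryl-4H-chromen-4-ones, which to my knowledge has not been shown for a tetrasubstituted 3-alkylflavone next to resident stereocentres.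

**Step 11**
Reactants: 16 tribenzyl ether of the biflavanone
Product: 17 (2S,3R)-5,7-dihydroxy-3-[(2S,3S)-5-hydroxy-7-methoxy-2-(4-methoxyphenyl)-4-oxochroman-3-yl]-2-(4-methoxyphenyl)chroman-4-one (CNP0184936.3)
Conditions: H2 (1 atm), 10% Pd/C, EtOAc–MeOH, rt
Reagents that add atoms: none
Why: Hydrogenolysis of the three benzyl ethers on palladium in a neutral medium, which should leave the enolisable C3 and C3'' centres, both ketones and the benzylic C2–O and C2''–O bonds untouched if stopped at full debenzylation.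

**Compound list**

1 | 1-(2,6-dihydroxy-4-methoxyphenyl)ethanone | CC(=O)c1c(O)cc(OC)cc1O | starting material
2 | 4-methoxybenzoyl chloride | COc1ccc(C(=O)Cl)cc1 | starting material
3 | 1-(2,6-dihydroxy-4-methoxyphenyl)-3-(4-methoxyphenyl)propane-1,3-dione | COc1ccc(C(=O)CC(=O)c2c(O)cc(OC)cc2O)cc1 | intermediate (not isolated)
4 | 5-hydroxy-7-methoxy-2-(4-methoxyphenyl)-4H-chromen-4-one | COc1ccc(-c2cc(=O)c3c(O)cc(OC)cc3o2)cc1 | intermediate
5 | 5-(benzyloxy)-7-methoxy-2-(4-methoxyphenyl)-4H-chromen-4-one | COc1ccc(-c2cc(=O)c3c(OCc4ccccc4)cc(OC)cc3o2)cc1 | intermediate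
6 | [5-(benzyloxy)-7-methoxy-2-(4-methoxyphenyl)-4-oxo-4H-chromen-3-yl]lithium | [Li]c1c(-c2ccc(OC)cc2)oc2cc(OC)cc(OCc3ccccc3)c2c1=O | intermediate (not isolated)
7 | 5-(benzyloxy)-3-iodo-7-methoxy-2-(4-methoxyphenyl)-4H-chromen-4-one | COc1ccc(-c2oc3cc(OC)cc(OCc4ccccc4)c3c(=O)c2I)cc1 | intermediate
8 | 1-(2,4,6-trihydroxyphenyl)ethanone | CC(=O)c1c(O)cc(O)cc1O | starting material
9 | 1-[2,4-bis(benzyloxy)-6-hydroxyphenyl]ethanone | CC(=O)c1c(O)cc(OCc2ccccc2)cc1OCc1ccccc1 | intermediate
10 | 1-[2,4-bis(benzyloxy)-6-(methoxymethoxy)phenyl]ethanone | CC(=O)c1c(OCOC)cc(OCc2ccccc2)cc1OCc1ccccc1 | intermediate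
11 | 1-[2,4-bis(benzyloxy)-6-(methoxymethoxy)phenyl]-2-[5-(benzyloxy)-7-methoxy-2-(4-methoxyphenyl)-4-oxo-4H-chromen-3-yl]ethanone | COCOc1cc(OCc2ccccc2)cc(OCc2ccccc2)c1C(=O)Cc1c(-c2ccc(OC)cc2)oc2cc(OC)cc(OCc3ccccc3)c2c1=O | intermediate
12 | 4-methoxybenzaldehyde | COc1ccc(C=O)cc1 | starting material
13 | (E)-1-[2,4-bis(benzyloxy)-6-(methoxymethoxy)phenyl]-2-[5-(benzyloxy)-7-methoxy-2-(4-methoxyphenyl)-4-oxo-4H-chromen-3-yl]-3-(4-methoxyphenyl)prop-2-en-1-one | COc1ccc(/C=C(/C(=O)c2c(OCOC)cc(OCc3ccccc3)cc2OCc2ccccc2)c2c(-c3ccc(OC)cc3)oc3cc(OC)cc(OCc4ccccc4)c3c2=O)cc1 | intermediate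
14 | (E)-1-[2,4-bis(benzyloxy)-6-hydroxyphenyl]-2-[5-(benzyloxy)-7-methoxy-2-(4-methoxyphenyl)-4-oxo-4H-chromen-3-yl]-3-(4-methoxyphenyl)prop-2-en-1-one | COc1ccc(/C=C(/C(=O)c2c(O)cc(OCc3ccccc3)cc2OCc2ccccc2)c2c(-c3ccc(OC)cc3)oc3cc(OC)cc(OCc4ccccc4)c3c2=O)cc1 | intermediate (key-step precursor)
15 | (2S,3R)-5,7-bis(benzyloxy)-3-[5-(benzyloxy)-7-methoxy-2-(4-methoxyphenyl)-4-oxo-4H-chromen-3-yl]-2-(4-methoxyphenyl)chroman-4-one | COc1ccc([C@H]2Oc3cc(OCc4ccccc4)cc(OCc4ccccc4)c3C(=O)[C@@H]2c2c(-c3ccc(OC)cc3)oc3cc(OC)cc(OCc4ccccc4)c3c2=O)cc1 | intermediate (key-step product)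
16 | (2S,3R)-5,7-bis(benzyloxy)-3-[(2S,3S)-5-(benzyloxy)-7-methoxy-2-(4-methoxyphenyl)-4-oxochroman-3-yl]-2-(4-methoxyphenyl)chroman-4-one | COc1ccc([C@H]2Oc3cc(OCc4ccccc4)cc(OCc4ccccc4)c3C(=O)[C@@H]2[C@@H]2C(=O)c3c(OCc4ccccc4)cc(OC)cc3O[C@@H]2c2ccc(OC)cc2)cc1 | intermediate
17 | (2S,3R)-5,7-dihydroxy-3-[(2S,3S)-5-hydroxy-7-methoxy-2-(4-methoxyphenyl)-4-oxochroman-3-yl]-2-(4-methoxyphenyl)chroman-4-one | COc1ccc([C@H]2Oc3cc(O)cc(O)c3C(=O)[C@@H]2[C@@H]2C(=O)c3c(O)cc(OC)cc3O[C@@H]2c2ccc(OC)cc2)cc1 | target

**Totals**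

Total step count: 11. Longest linear sequence: 9 steps (steps 1, 2, 3, 6, 7, 8, 9, 10, 11).

**Steps most likely to fail**

1. Step 10 (proposed new method). The tetrasubstituted C2''=C3'' bond may not turn over at ruthenium. Hydrogen may arrive on the wrong face if the resident C3 centre opposes the carbene. The C4 and C4'' carbonyls may be reduced further. Traces of alkoxide from catalyst formation may epimerise C3 or C3'' or open ring C of unit 1. The fallback sets out from 15 and returns at 17, using heterogeneous syn hydrogenation, a known way to take a flavone C2=C3 bond to the flavanone. Hydrogenolysis of 15 (H2, 10% Pd/C, EtOAc–MeOH) gives (2S,3R)-5,7-dihydroxy-3-[5-hydroxy-7-methoxy-2-(4-methoxyphenyl)-4-oxo-4H-chromen-3-yl]-2-(4-methoxyphenyl)chroman-4-one F1. This is hydrogenated over Pd(OH)2/C in EtOAc–AcOH under pressure; both hydrogens come from the metal surface, so C2''/C3'' are again cis. The facial choice is then left to the resident C2/C3 centres, and 17 would be separated by preparative HPLC from its (2''R,3''R) isomer, (2S,3R)-5,7-dihydroxy-3-[(2R,3R)-5-hydroxy-7-methoxy-2-(4-methoxyphenyl)-4-oxochroman-3-yl]-2-(4-methoxyphenyl)chroman-4-one F2.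

2. Step 9 (key step). The α-flavonyl group offers weaker two-point binding than an α-ester, so enantioface discrimination may be low. The uncatalysed closure may compete. C2 may erode by reversible ring opening through the acidic C3–H. The fallback sets out from 14 and returns at 15, replacing catalyst control by resolution. Base-mediated chalcone–flavanone isomerisation (NaOAc, EtOH, 50 °C) gives the racemic trans flavanone, that is 15 together with (2R,3S)-5,7-bis(benzyloxy)-3-[5-(benzyloxy)-7-methoxy-2-(4-methoxyphenyl)-4-oxo-4H-chromen-3-yl]-2-(4-methoxyphenyl)chroman-4-one F3. The two are separated on a chiral stationary phase (preparative SFC). F3 is returned to the racemate under the same conditions, through ring opening and reclosure, and recycled.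

3. Step 6. The enolate or the base may attack the pyranone ring of the iodoflavone, the C–I bond may be reduced, or reductive elimination at the hindered C3 may be slow. The fallback sets out from 7 and returns at 11, building the ketone from a flavone-3-acetic acid instead. Negishi-type coupling of 7 with the Reformatsky reagent BrZnCH2CO2tBu (Pd(dba)2, tri-tert-butylphosphine, THF) gives tert-butyl 2-[5-(benzyloxy)-7-methoxy-2-(4-methoxyphenyl)-4-oxo-4H-chromen-3-yl]acetate F4. Trifluoroacetic acid in CH2Cl2 frees 2-[5-(benzyloxy)-7-methoxy-2-(4-methoxyphenyl)-4-oxo-4H-chromen-3-yl]acetic acid F5. BF3·OEt2-promoted Friedel–Crafts acylation of commercial 3,5-bis(benzyloxy)phenol ortho to its hydroxyl gives 1-[2,4-bis(benzyloxy)-6-hydroxyphenyl]-2-[5-(benzyloxy)-7-methoxy-2-(4-methoxyphenyl)-4-oxo-4H-chromen-3-yl]ethanone F6. MOM protection as in step 5 then gives 11.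

**Further compounds**

F1 | step 10 | (2S,3R)-5,7-dihydroxy-3-[5-hydroxy-7-methoxy-2-(4-methoxyphenyl)-4-oxo-4H-chromen-3-yl]-2-(4-methoxyphenyl)chroman-4-one | COc1ccc([C@H]2Oc3cc(O)cc(O)c3C(=O)[C@@H]2c2c(-c3ccc(OC)cc3)oc3cc(OC)cc(O)c3c2=O)cc1
F2 | step 10 | (2S,3R)-5,7-dihydroxy-3-[(2R,3R)-5-hydroxy-7-methoxy-2-(4-methoxyphenyl)-4-oxochroman-3-yl]-2-(4-methoxyphenyl)chroman-4-one | COc1ccc([C@H]2Oc3cc(O)cc(O)c3C(=O)[C@@H]2[C@H]2C(=O)c3c(O)cc(OC)cc3O[C@H]2c2ccc(OC)cc2)cc1
F3 | step 9 | (2R,3S)-5,7-bis(benzyloxy)-3-[5-(benzyloxy)-7-methoxy-2-(4-methoxyphenyl)-4-oxo-4H-chromen-3-yl]-2-(4-methoxyphenyl)chroman-4-one | COc1ccc([C@@H]2Oc3cc(OCc4ccccc4)cc(OCc4ccccc4)c3C(=O)[C@H]2c2c(-c3ccc(OC)cc3)oc3cc(OC)cc(OCc4ccccc4)c3c2=O)cc1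
F4 | step 6 | tert-butyl 2-[5-(benzyloxy)-7-methoxy-2-(4-methoxyphenyl)-4-oxo-4H-chromen-3-yl]acetate | COc1ccc(-c2oc3cc(OC)cc(OCc4ccccc4)c3c(=O)c2CC(=O)OC(C)(C)C)cc1
F5 | step 6 | 2-[5-(benzyloxy)-7-methoxy-2-(4-methoxyphenyl)-4-oxo-4H-chromen-3-yl]acetic acid | COc1ccc(-c2oc3cc(OC)cc(OCc4ccccc4)c3c(=O)c2CC(=O)O)cc1
F6 | step 6 | 1-[2,4-bis(benzyloxy)-6-hydroxyphenyl]-2-[5-(benzyloxy)-7-methoxy-2-(4-methoxyphenyl)-4-oxo-4H-chromen-3-yl]ethanone | O=C(Cc1c(-c2ccc(OC)cc2)oc2cc(OC)cc(OCc3ccccc3)c2c1=O)c1c(O)cc(OCc2ccccc2)cc1OCc1ccccc1
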